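Birch at 5.00 h accounts for 99.4% of the substrate charged. In cedar, target falls to 0% by 20.0 h while side product climbs to 64.8%. Target therefore goes on with substrate to side product, and each side product holds one substrate that passed through target and one that did not.

| setting | birch | cedar | elm | oak | south | north-east | east | west | north-west |
|---|---|---|---|---|---|---|---|---|---|
| substrate | 0.10 M | 0.10 M | 0.10 M | 0.10 M | 0.10 M | 0.10 M | 0.10 M | 0.10 M | 0.10 M (fed, over 12 h) |
| coupling partner | 0.070 M | 0.035 M | 0.053 M | 0.070 M | 0.0700 M (fed, over 12 h) | 0.0700 M (fed, over 3.0 h) | 0.0700 M | 0.0700 M (in portions, 5, over 12 h) | 0.0700 M |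
| free catalyst | 1 mM | 1 mM | 1 mM | 1.5 mM | 1.0 mM | 1.0 mM | 1.0 mM | 1.0 mM | 1.0 mM |
| remark | run made earlier | run made earlier | run made earlier | run made earlier | all else is in the flask from the start; the feed brings no volume worth counting | all else is in the flask from the start; the feed brings no volume worth counting | everything together at the start | first portion at the start, last at 12 h | all else is in the flask from the start; the feed brings no volume worth counting |
| time |  |  |  |  | 20 h | 20 h | 20 h | 20 h | 20 h |

| run | time / h | side product / % | target / % | substrate / % |
|---|---|---|---|---|
| birch | 5.00 | 51.7 | 31.3 | 16.4 |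
| birch | 10.0 | 67.8 | 23.6 | 7.2 |
| birch | 15.0 | 76.4 | 21.1 | 3.4 |
| birch | 20.0 | 80.2 | 18.5 | 3.9 |
| cedar | 1.50 | 13.8 | 17.9 | 67.5 |
| cedar | 4.00 | 37.3 | 13.4 | 48.2 |
| cedar | 8.00 | 55.0 | 2.7 | 39.7 |
| cedar | 20.0 | 64.8 | 0 | 35.5 |
| elm | 5.00 | 51.2 | 21.1 | 28.9 |
| elm | 10.0 | 69.7 | 13.2 | 18.0 |
| elm | 15.0 | 78.1 | 7.2 | 15.3 |
| elm | 20.0 | 81.1 | 5.1 | 12.5 |
| oak | 1.50 | 22.4 | 35.8 | 43.1 |
| oak | 4.00 | 46.9 | 37.1 | 16.5 |
| oak | 8.00 | 62.4 | 28.6 | 8.0 |
| oak | 20.0 | 76.9 | 21.7 | 1.8 |

(each reading ± 1 percentage point)

- percentages count the substrate that a species holds: one side product counts as two
- the earlier runs were read with a standard deviation of 1 percentage point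

1. the flask with the highest amount of side product, in percent of the substrate charged ("all alike" if they lie within 1.5 percentage points) (south / north-east / east / west / north-west / all alike)
2. final side product, as a percentage of the substrate charged, in south
3. final side product, as a percentage of the substrate charged, in north-east
4. final side product, as a percentage of the substrate charged, in east
5. final side product, as a percentage of the substrate charged, in west
6. final side product, as a percentage of the substrate charged, in north-west

The quantity to follow is the delivered share: the fraction of the substrate charge that has ever become target, at one coupling partner each.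

delivered share = target + half the side product

substrate gone: side product = twice (the whole charge less the share)

target gone: side product = twice the share

Birch at 20.0 h reads a share of 58.6%, above one half, so substrate is the limiting reagent of the second step. Side product in birch then heads for 82.8%, the end level: twice what the share leaves short of the charge, read with the scatter of the readings.

East is the birch recipe, so its curve is birch's. Side product in birch reads 51.7% at 5.00 h, then gains 16 points, 8.6 points and 3.8 points over the next equal spans. The share in birch reads 57.1% at that first reading, against 58.6% at 20.0 h, so its knee lies before the first reading. This reckoning puts east near birch's 80.2%, which is 2.6 points short of the level.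

Birch charged 70.0% of partner and delivered 58.6%, so 11 points is missing. Cedar charged 35.0% and delivered 32.4%, so 2.6 points is missing. The missing share in birch reads 4.38 times cedar's on 2.00 times the charge, against 4.00 for the square of that ratio; this is a reading from small differences and carries their scatter. A feed that holds partner low should therefore move the share towards 70.0%, and that share, with substrate gone, gives a floor of 60.0%. This reckoning sets south, west and north-east between floor and level, at about 71.4%, and leaves north-west open.

The forecast named east at 80%, with 52% in south, 79% in north-east, 54% in west and 55% in north-west, holding that “slow feeds waste partner after the catalyst dies”; its south and west lie below the floor of this reckoning.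

East gives 79.3%, the highest, against 69.7% in south, 69.2% in north-east, 72.4% in west and 68.2% in north-west.

    coupling partner + free catalyst → catalyst intermediate A (k = 1500 M⁻¹ h⁻¹)
    substrate + catalyst intermediate A ⇌ catalyst intermediate B (K = 3.40 M⁻¹, k = 540 M⁻¹ h⁻¹)
    substrate + target → side product (k = 5.30 M⁻¹ h⁻¹)
    catalyst intermediate B → free catalyst + target (k = 2200 h⁻¹)
    2 coupling partner → self-condensation product (k = 1.90 M⁻¹ h⁻¹)

Left until 200 h, east stands at 84.8%, which is 2 points above the end level of 82.8%. North-west at 20.0 h holds 3.92% target and 68.2% side product, a share of 38.0%, below one half. Twice that share gives 76.0%, and north-west at 200 h stands at 76.0%.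

(The data were computed for an exercise; the scatter is artificial.)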